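**Retrosynthetic overview**

- The target is a triflavanoid: ring A of a (2R,3S)-catechin core is bonded at C6 and at C8 to C4 of two (2R,3S,4S)-fisetinidol units. In each outer unit, ring C (O1, C2, C3, C4, C4a, C8a) carries the all-trans 2-aryl/3-hydroxy/4-aryl triad, and this ring is the retron on which the plan rests.
- Disconnection 1: global deprotection leads back to an undeca-O-benzyl trimer whose two outer 3-oxygens are acetylated.
- Disconnection 2 (key): both outer rings C are opened across O1–C2 and C3–C4, giving a benzylated catechin with two (2-hydroxyaryl)carbinol arms at C6/C8 (two latent ortho-quinone methides) and two molecules of an (E)-β-acetoxystyrene.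
- Disconnection 3: the arms come from 6,8-dibromo-penta-O-benzylcatechin by bromine–lithium exchange and addition to a salicylaldehyde ether; the enol acetate comes from an (E)-styryltrifluoroborate by oxidative C–O coupling.
- Ring order: rings A and C of the core are taken from (+)-catechin; the two outer rings C are formed last, in one operation.

Key step: step 10

Assumption: one enantiomer of the phosphoric acid is matched to the required 2R,3S,4S sense at both methides; which one is not assigned in advance.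
Assumption: in steps 5 and 10 the C8 site is drawn as reacting first; the order has no bearing on the product.
Remark: aldehydes 5 and 12 are catalogue compounds, each one benzylation away from 2,4-dihydroxybenzaldehyde and 3,4-dihydroxybenzaldehyde.

**Route**

Step 1
Reactants: 1 (+)-catechin
Product: 2 5,7,3',4'-tetra-O-benzyl-(+)-catechin (2R,3S)
Conditions: BnBr (4.4 equiv), K2CO3 (5 equiv), DMF, 0 °C → rt
Reagents that add atoms: benzyl bromide, BrCc1ccccc1
Why: Williamson etherification with a carbonate base alkylates only the four phenols and leaves the secondary 3-OH and the C2/C3 centres untouched.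

Step 2
Reactants: 2 5,7,3',4'-tetra-O-benzyl-(+)-catechin
Product: 3 3,5,7,3',4'-penta-O-benzyl-(+)-catechin (2R,3S)
Conditions: NaH (1.3 equiv), BnBr (1.3 equiv), DMF, 0 °C → rt
Reagents that add atoms: benzyl bromide, BrCc1ccccc1
Why: Williamson etherification of the 3-alkoxide; with every phenol already capped, base-induced opening of ring C and epimerisation at C2 cannot occur.

Step 3
Reactants: 3 3,5,7,3',4'-penta-O-benzyl-(+)-catechin
Product: 4 6,8-dibromo-3,5,7,3',4'-penta-O-benzylcatechin (2R,3S)
Conditions: NBS (2.1 equiv), CH2Cl2, −20 °C → rt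
Reagents that add atoms: N-bromosuccinimide, O=C1CCC(=O)N1Br
Why: electrophilic aromatic bromination; the phloroglucinol-type ring A is far more nucleophilic than ring B, so its two free positions (C8, then C6) should be substituted first.

Step 4
Reactants: 5 4-benzyloxy-2-hydroxybenzaldehyde
Product: 6 2-allyloxy-4-benzyloxybenzaldehyde
Conditions: allyl bromide (1.3 equiv), K2CO3, DMF, 50 °C
Reagents that add atoms: allyl bromide, C=CCBr
Why: Williamson etherification of the chelated 2-OH installs a phenol mask that tolerates organolithiums and can later be removed without acid.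

Step 5
Reactants: 4 6,8-dibromo-3,5,7,3',4'-penta-O-benzylcatechin; 6 2-allyloxy-4-benzyloxybenzaldehyde (2.2 equiv in total)
Product: 10 6,8-bis[(2-allyloxy-4-benzyloxyphenyl)hydroxymethyl]-3,5,7,3',4'-penta-O-benzylcatechin (carbinol epimers), via 6-bromo-8-lithio-penta-O-benzylcatechin 7 (not isolated), via lithium alkoxide of the 6-bromo-8-carbinol mono-adduct 8 (not isolated), via 6-lithio derivative of the mono-adduct alkoxide 9 (not isolated)
Conditions: n-BuLi (1.05 equiv), THF, −78 °C; 6 (1.0 equiv); n-BuLi (1.1 equiv), −78 °C; 6 (1.2 equiv); H2O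
Reagents that add atoms: none
Why: bromine–lithium exchange followed by 1,2-addition to the aldehyde, run one site at a time so that only mono-aryllithiums flanked by two alkoxy groups are generated; the two carbinol centres form without control, which is harmless because both become sp2 in step 10.

Step 6
Reactants: 10 6,8-bis[(2-allyloxy-4-benzyloxyphenyl)hydroxymethyl]-penta-O-benzylcatechin
Product: 11 6,8-bis[(4-benzyloxy-2-hydroxyphenyl)hydroxymethyl]-3,5,7,3',4'-penta-O-benzylcatechin (carbinol epimers)
Conditions: Pd(PPh3)4 (5 mol %), morpholine (10 equiv), THF, rt; Et3N-deactivated silica, used promptly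
Reagents that add atoms: none
Why: Tsuji–Trost deallylation (π-allyl formation at zerovalent palladium, capture by morpholine) frees both ortho phenols under basic, non-ionising conditions that spare the acid-labile benzhydrols and the benzyl ethers.

Step 7
Reactants: 12 3,4-dibenzyloxybenzaldehyde
Product: 13 (E)-2-[2-(3,4-dibenzyloxyphenyl)ethenyl]-4,4,5,5-tetramethyl-1,3,2-dioxaborolane
Conditions: CH2(Bpin)2 (1.2 equiv), lithium 2,2,6,6-tetramethylpiperidide (1.2 equiv), THF, 0 °C; then 12, −78 °C → rt
Reagents that add atoms: bis(pinacolato)borylmethane, CC1(C)OB(CB2OC(C)(C)C(C)(C)O2)OC1(C)C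
Why: boron-Wittig olefination, in which the α-boryl carbanion adds to the aldehyde and syn elimination of a boron oxide delivers the 1,2-disubstituted alkenylboronate with (E)-geometry.

Step 8
Reactants: 13 (E)-styrylboronic pinacol ester
Product: 14 potassium (E)-[2-(3,4-dibenzyloxyphenyl)ethenyl]trifluoroborate
Conditions: KHF2 (4 equiv), MeOH/H2O, rt
Reagents that add atoms: potassium hydrogen difluoride, F.[F-].[K+]
Why: ligand exchange at boron (boronate to trifluoroborate) gives a crystalline coupling partner without touching the alkene geometry.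

Step 9
Reactants: 14 potassium (E)-styryltrifluoroborate
Product: 15 (E)-2-(3,4-dibenzyloxyphenyl)vinyl acetate
Conditions: AcOH (2 equiv), Cu(OAc)2 (20 mol %), DMAP (40 mol %), 4 Å MS, O2 (1 atm), MeCN, 40 °C
Reagents that add atoms: acetic acid, CC(=O)O
Why: Chan–Lam-type oxidative C–O coupling of an alkenyltrifluoroborate with a carboxylic acid runs through transmetalation to copper and reductive elimination, so the (E)-geometry should be retained.

Step 10
Reactants: 11 6,8-bis[(4-benzyloxy-2-hydroxyphenyl)hydroxymethyl]-penta-O-benzylcatechin; 15 (E)-2-(3,4-dibenzyloxyphenyl)vinyl acetate (5 equiv)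
Product: 19 undeca-O-benzyl bis-fisetinidol-(4α→6:4α→8)-catechin bearing an acetate on each outer 3-oxygen (2R,3S,4S in both outer rings C), via C8-arm ortho-quinone methide 16 (not isolated), via C8 mono-cycloadduct carrying the C6 carbinol arm 17 (not isolated), via C6-arm ortho-quinone methide of the mono-cycloadduct 18 (not isolated)
Conditions: 3,3'-bis(2,4,6-triisopropylphenyl)-1,1'-binaphthyl-2,2'-diyl hydrogen phosphate (20 mol %, whichever enantiomer gives 19), 5 Å MS, CH2Cl2 (0.02 M), −20 °C → rt
Reagents that add atoms: none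
Why: Proposed new method: the phosphoric acid dehydrates each ortho-hydroxybenzhydrol arm to a hydrogen-bonded (E)-ortho-quinone methide, whose methide carbon is attacked by the acetoxy-bearing alkene carbon of 15 while the quinone oxygen bonds to the benzylic alkene carbon, an asynchronous inverse-electron-demand oxa-[4+2] that is then repeated at the second arm. The closest known reaction type is the chiral-phosphoric-acid-catalysed hetero-Diels–Alder reaction of in situ ortho-quinone methides with styrenes and (E)-propenylarenes, the untested element being a β-acyloxystyrene as the 2π partner. Each of the two pyran rings (ring C of an outer unit) closes by intermolecular [4+2] cycloaddition that forms C3–C4 and O1–C2 together, and in the stepwise limit the second bond is a 6-exo-trig capture of the para-benzyloxybenzyl cation by the phenolic oxygen. C2 and C3 take their trans relation from the (E)-geometry of 15 (suprafacial addition, backed in a stepwise path by anti opening of an acetoxonium ion), C4 takes its cis relation to C2 from the aryl-endo transition state of the (E)-methide, and the absolute sense in both rings comes from the methide face left open by the chiral phosphate, the all-equatorial triad being also the thermodynamic one. The step needs the regiochemistry in which the aryl group and not the acyloxy group polarises the alkene, which the para-benzyloxy substituent secures by stabilising positive charge at C2 far better than acetoxy could at C3, and it needs trapping to outrun self-condensation of the methide, which the excess of 15 and the stabilising 2,4,6-trioxygenated catechin ring on the methide carbon should provide. Cross-trapping between the two arms is excluded because a ring spanning C6 and C8 would be a strained metacyclophane.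

Step 11
Reactants: 19 undeca-O-benzyl trimer diacetate
Product: 20 undeca-O-benzyl bis-fisetinidol-(4α→6:4α→8)-catechin with both outer 3-OH groups free
Conditions: K2CO3 (0.5 equiv), MeOH/THF 1:1, rt
Reagents that add atoms: none
Why: base-catalysed transesterification (Zemplén-type methanolysis) removes the two secondary acetates, while benzyl ethers, the C4–aryl bonds and all stereocentres are inert to mild carbonate.

Step 12
Reactants: 20 undeca-O-benzyl trimer diol
Product: 21 fisetinidol-(4α→6)-[fisetinidol-(4α→8)]-catechin (CNP0289228.3)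
Conditions: H2 (1 atm), Pd(OH)2/C (20 wt %), THF/MeOH 1:1, rt
Reagents that add atoms: none
Why: heterogeneous hydrogenolysis cleaves the eleven O-benzyl ethers, while the cyclic C2–O1 ethers and the hindered diarylmethine C4–aryl bonds are expected to survive as in standard proanthocyanidin deprotection, so no stereocentre is touched.

**Compound list**

1 | (+)-catechin, (2R,3S) | Oc1cc(O)c2c(c1)O[C@H](c1ccc(O)c(O)c1)[C@@H](O)C2 | starting material
2 | 5,7,3',4'-tetra-O-benzyl-(+)-catechin | c1c(OCc5ccccc5)c2c(cc1OCc5ccccc5)O[C@H](c6ccc(OCc5ccccc5)c(OCc5ccccc5)c6)[C@@H](O)C2 | intermediate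
3 | 3,5,7,3',4'-penta-O-benzyl-(+)-catechin | c1c(OCc5ccccc5)c2c(cc1OCc5ccccc5)O[C@H](c6ccc(OCc5ccccc5)c(OCc5ccccc5)c6)[C@@H](OCc5ccccc5)C2 | intermediate
4 | 6,8-dibromo-3,5,7,3',4'-penta-O-benzylcatechin | Brc1c(OCc5ccccc5)c2c(c(Br)c1OCc5ccccc5)O[C@H](c6ccc(OCc5ccccc5)c(OCc5ccccc5)c6)[C@@H](OCc5ccccc5)C2 | intermediate
5 | 4-benzyloxy-2-hydroxybenzaldehyde | O=Cc1ccc(OCc2ccccc2)cc1O | starting material
6 | 2-allyloxy-4-benzyloxybenzaldehyde | O=Cc1ccc(OCc2ccccc2)cc1OCC=C | intermediate
7 | 6-bromo-8-lithio-penta-O-benzylcatechin | Brc1c(OCc5ccccc5)c2c(c([Li])c1OCc5ccccc5)O[C@H](c6ccc(OCc5ccccc5)c(OCc5ccccc5)c6)[C@@H](OCc5ccccc5)C2 | intermediate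
8 | lithium alkoxide of 6-bromo-8-[(2-allyloxy-4-benzyloxyphenyl)hydroxymethyl]-penta-O-benzylcatechin | Brc1c(OCc5ccccc5)c2c(c(C(O[Li])c3ccc(OCc5ccccc5)cc3OCC=C)c1OCc5ccccc5)O[C@H](c6ccc(OCc5ccccc5)c(OCc5ccccc5)c6)[C@@H](OCc5ccccc5)C2 | intermediate
9 | 6-lithio derivative of alkoxide 8 | [Li]c1c(OCc5ccccc5)c2c(c(C(O[Li])c3ccc(OCc5ccccc5)cc3OCC=C)c1OCc5ccccc5)O[C@H](c6ccc(OCc5ccccc5)c(OCc5ccccc5)c6)[C@@H](OCc5ccccc5)C2 | intermediate
10 | 6,8-bis[(2-allyloxy-4-benzyloxyphenyl)hydroxymethyl]-penta-O-benzylcatechin (carbinol epimers) | OC(c1ccc(OCc5ccccc5)cc1OCC=C)c1c(OCc5ccccc5)c2c(c(C(O)c3ccc(OCc5ccccc5)cc3OCC=C)c1OCc5ccccc5)O[C@H](c6ccc(OCc5ccccc5)c(OCc5ccccc5)c6)[C@@H](OCc5ccccc5)C2 | intermediate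
11 | 6,8-bis[(4-benzyloxy-2-hydroxyphenyl)hydroxymethyl]-penta-O-benzylcatechin (carbinol epimers) | OC(c1ccc(OCc5ccccc5)cc1O)c1c(OCc5ccccc5)c2c(c(C(O)c3ccc(OCc5ccccc5)cc3O)c1OCc5ccccc5)O[C@H](c6ccc(OCc5ccccc5)c(OCc5ccccc5)c6)[C@@H](OCc5ccccc5)C2 | intermediate
12 | 3,4-dibenzyloxybenzaldehyde | O=Cc1ccc(OCc2ccccc2)c(OCc2ccccc2)c1 | starting material
13 | (E)-2-[2-(3,4-dibenzyloxyphenyl)ethenyl]-4,4,5,5-tetramethyl-1,3,2-dioxaborolane | CC1(C)OB(/C=C/c2ccc(OCc3ccccc3)c(OCc3ccccc3)c2)OC1(C)C | intermediate
14 | potassium (E)-[2-(3,4-dibenzyloxyphenyl)ethenyl]trifluoroborate | [K+].F[B-](F)(F)/C=C/c1ccc(OCc2ccccc2)c(OCc2ccccc2)c1 | intermediate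
15 | (E)-2-(3,4-dibenzyloxyphenyl)vinyl acetate | CC(=O)O/C=C/c1ccc(OCc2ccccc2)c(OCc2ccccc2)c1 | intermediate
16 | (E)-ortho-quinone methide at the C8 arm, C6 carbinol arm intact | OC(c1ccc(OCc5ccccc5)cc1O)c1c(OCc5ccccc5)c2c(c(/C=C3/C(=O)C=C(OCc5ccccc5)C=C3)c1OCc5ccccc5)O[C@H](c6ccc(OCc5ccccc5)c(OCc5ccccc5)c6)[C@@H](OCc5ccccc5)C2 | intermediate
17 | mono-cycloadduct: 3-O-acetyl-tri-O-benzylfisetinidol-(4α→8)-penta-O-benzylcatechin carrying the C6 carbinol arm | OC(c1ccc(OCc5ccccc5)cc1O)c1c(OCc5ccccc5)c2c(c([C@@H]3c4ccc(OCc5ccccc5)cc4O[C@H](c6ccc(OCc5ccccc5)c(OCc5ccccc5)c6)[C@H]3OC(C)=O)c1OCc5ccccc5)O[C@H](c6ccc(OCc5ccccc5)c(OCc5ccccc5)c6)[C@@H](OCc5ccccc5)C2 | intermediate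
18 | (E)-ortho-quinone methide at the C6 arm of mono-cycloadduct 17 | O=C1C=C(OCc5ccccc5)C=C/C1=C\c1c(OCc5ccccc5)c2c(c([C@@H]3c4ccc(OCc5ccccc5)cc4O[C@H](c6ccc(OCc5ccccc5)c(OCc5ccccc5)c6)[C@H]3OC(C)=O)c1OCc5ccccc5)O[C@H](c6ccc(OCc5ccccc5)c(OCc5ccccc5)c6)[C@@H](OCc5ccccc5)C2 | intermediate
19 | undeca-O-benzyl trimer with acetates on both outer 3-oxygens | c5ccccc5COc1ccc2c(c1)O[C@H](c6ccc(OCc5ccccc5)c(OCc5ccccc5)c6)[C@@H](OC(C)=O)[C@@H]2c1c(OCc5ccccc5)c2c(c([C@@H]3c4ccc(OCc5ccccc5)cc4O[C@H](c6ccc(OCc5ccccc5)c(OCc5ccccc5)c6)[C@H]3OC(C)=O)c1OCc5ccccc5)O[C@H](c6ccc(OCc5ccccc5)c(OCc5ccccc5)c6)[C@@H](OCc5ccccc5)C2 | intermediate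
20 | undeca-O-benzyl trimer, outer 3-OH groups free | c5ccccc5COc1ccc2c(c1)O[C@H](c6ccc(OCc5ccccc5)c(OCc5ccccc5)c6)[C@@H](O)[C@@H]2c1c(OCc5ccccc5)c2c(c([C@@H]3c4ccc(OCc5ccccc5)cc4O[C@H](c6ccc(OCc5ccccc5)c(OCc5ccccc5)c6)[C@H]3O)c1OCc5ccccc5)O[C@H](c6ccc(OCc5ccccc5)c(OCc5ccccc5)c6)[C@@H](OCc5ccccc5)C2 | intermediate
21 | fisetinidol-(4α→6)-[fisetinidol-(4α→8)]-catechin (CNP0289228.3) | Oc1ccc2c(c1)O[C@H](c1ccc(O)c(O)c1)[C@@H](O)[C@@H]2c1c(O)c2c(c([C@@H]3c4ccc(O)cc4O[C@H](c4ccc(O)c(O)c4)[C@H]3O)c1O)O[C@H](c1ccc(O)c(O)c1)[C@@H](O)C2 | target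

**Step count and risks**

Total step count: 12. Longest linear sequence: 8 (steps 1, 2, 3, 5, 6, 10, 11, 12).

Steps most likely to fail:

1. Step 10 (key step). The alkene may add with reversed regiochemistry (acyloxy-directed, giving acetal-type chromans). Face selection at one or both methides may be poor against the remote catechin stereocentres, giving diastereomeric trimers. The methide may also self-condense faster than it is trapped. The fallback uses the known acid-catalysed flavan-3,4-diol/flavan-3-ol condensation and sets out from 1. Purchased (2R,3R)-fustin is reduced with NaBH4 in EtOH to (2R,3S,4R)-leucofisetinidin, (+)-mollisacacidin F1. F1 (2.5 equiv) and (+)-catechin 1 are then stirred in 0.1 M aqueous HCl at rt, so that the flavan-4-yl cation alkylates C8 and then C6 of ring A, mainly anti to the 3-hydroxyl. After chromatographic removal of biflavanoids and 4β epimers this comes back to the route directly at target 21.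

2. Step 5. The second bromine–lithium exchange may stall, or the second aryllithium may be quenched by proton transfer before it adds, leaving mono-arylated material. The fallback separates the two C–C bond formations and sets out from 4. One exchange (n-BuLi, 1.0 equiv, THF, −78 °C) and addition of 6 (1.0 equiv) would give, after isolation, the mono-adduct bromide F2 (drawn as the C8 adduct; the C6 regioisomer behaves alike). F2 is capped as its triethylsilyl ether F3 (TESCl, imidazole, DMF). A second exchange on this neutral substrate (t-BuLi, 2 equiv, −78 °C) and addition of 6 gives the mono-silylated bis-adduct F4, and TBAF in THF removes the silyl group to come back at 10.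

3. Step 9. Protodeboronation or homocoupling of the electron-rich styryl boron species may erode the oxidative coupling, or the alkene geometry may be lost. The fallback sets out from 12. Wittig methoxymethylenation (MeOCH2PPh3Cl, KOt-Bu, THF) gives the enol ether F5 (E/Z). Mild hydrolysis (aqueous HCl, THF) gives (3,4-dibenzyloxyphenyl)acetaldehyde F6. Enol acetylation (Ac2O, KOAc, 120 °C), iodine-catalysed equilibration towards the (E)-isomer and crystallisation or chromatography on AgNO3-impregnated silica come back at 15.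

**Further compounds**

F1 | step 10 | (2R,3S,4R)-leucofisetinidin, (+)-mollisacacidin | Oc1ccc2c(c1)O[C@H](c1ccc(O)c(O)c1)[C@@H](O)[C@@H]2O
F2 | step 5 | 6-bromo-8-[(2-allyloxy-4-benzyloxyphenyl)hydroxymethyl]-penta-O-benzylcatechin | Brc1c(OCc5ccccc5)c2c(c(C(O)c3ccc(OCc5ccccc5)cc3OCC=C)c1OCc5ccccc5)O[C@H](c6ccc(OCc5ccccc5)c(OCc5ccccc5)c6)[C@@H](OCc5ccccc5)C2
F3 | step 5 | triethylsilyl ether of F2 | Brc1c(OCc5ccccc5)c2c(c(C(O[Si](CC)(CC)CC)c3ccc(OCc5ccccc5)cc3OCC=C)c1OCc5ccccc5)O[C@H](c6ccc(OCc5ccccc5)c(OCc5ccccc5)c6)[C@@H](OCc5ccccc5)C2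
F4 | step 5 | bis-adduct with the C8 carbinol as triethylsilyl ether | OC(c1ccc(OCc5ccccc5)cc1OCC=C)c1c(OCc5ccccc5)c2c(c(C(O[Si](CC)(CC)CC)c3ccc(OCc5ccccc5)cc3OCC=C)c1OCc5ccccc5)O[C@H](c6ccc(OCc5ccccc5)c(OCc5ccccc5)c6)[C@@H](OCc5ccccc5)C2
F5 | step 9 | 1,2-dibenzyloxy-4-(2-methoxyethenyl)benzene (E/Z) | COC=Cc1ccc(OCc2ccccc2)c(OCc2ccccc2)c1
F6 | step 9 | (3,4-dibenzyloxyphenyl)acetaldehyde | O=CCc1ccc(OCc2ccccc2)c(OCc2ccccc2)c1
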